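**The problem**

The target 23 is a drimane. A trans-fused decalin (rings A and B) with four contiguous stereocenters (C5, C8, C9, C10) is joined through the exocyclic trisubstituted alkene C11=C1′ to a five-membered ring C. Ring C is a vinylogous acid (hydroxyl on C2′, ketone on C4′) with a secondary chloride on the stereogenic carbon C5′, and C9 stands cis to C2′ across the alkene. C5, C9 and C10 have the configuration of the labdane chiral pool. The tertiary alcohol at C8 is axial (β) and cis to the C9 side chain, the opposite of the commercial lactone, but this is the thermodynamically preferred arrangement of the lactone, so C8 can be corrected by equilibration. C5′ lies beyond a planar alkene, four bonds from C9, so the decalin cannot be expected to control it directly and a stereochemical relay is needed. The fragile points are: the C5′–H bond (α to a carbonyl, allylic, chlorine-bearing; epimerization and loss of HCl); the vinylogous acid next to the 8β-hydroxyl (cyclic enol ether under dehydrating acid); the tertiary alcohol; and every intermediate with a C11 carbonyl β to the C8 oxygen (retro-aldol, β-elimination). The enabling feature is the pattern of ring C: oxygen on C2′ and C4′, chlorine on sp3 C5′ and an exocyclic alkene at C1′. This is what a pentadienyl cation spanning C1′–C5′ leaves behind when C1′ is the central carbon of a 1-alkoxyallene (C11=C1′=C2′) and C5′ the end of a chloroalkene, and the allene axis can carry configuration from C11 to C5′.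

**Retrosynthesis**

Endgame. 23 is traced to its C8 triethylsilyl ether 22 and then to the C2′ ethyl enol ether 21. No skeletal bond is cut. The silyl ether keeps the 8β-oxygen away from C2′ while ring C is made and unmasked, and the enol ether is the form in which the ring-forming step releases the vinylogous acid. The forward steps must be mild enough to leave C5′ untouched.

Ring C (C1′–C5′). 21 is opened to the acyclic carbinol 19, an (aS)-1-ethoxyallene carrying a (Z)-3-chloro-2-methoxyallyl alcohol on C2′. Cutting C1′–C5′ is preferred to cutting C11=C1′ (a condensation onto a preformed chlorocyclopentenone), because that alternative controls neither alkene geometry nor C5′. Here one conrotatory closure sets the ring, the alkene geometry and C5′ together, with chlorine already in place. The forward reaction must ionize C3′ without acid (the allenyl ether would be protonated) and without a base able to deprotonate C5′ of the cyclized cation.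

C2′–C3′. 19 divides into the lithiated allenyl ether 18 (from 12) and (Z)-3-chloro-2-methoxyacrolein 17. This is the convergent cut: all drimane stereochemistry and the axis are on one side, a four-carbon aldehyde on the other. The addition must proceed with retention of the axis and at the carbonyl carbon only. C3′ needs no control.

The allene axis (C11, C1′, C2′). 12 is traced to the propargylic alcohol 9 by a stereospecific reductive 1,3-transposition, which converts the C11 carbinol center into the axis. 9 comes from aldehyde 6 and ethoxyacetylene 7 (C11–C1′). The alternative, base isomerization of a propargyl ether, gives the same allene without control of the axis. The forward sequence requires the (11S) alcohol and a transposition that tolerates an ynol ether.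

Decalin. 6 is the silyl ether of 8β-hydroxydriman-11-al 5. 5 is reached from (+)-sclareolide 1 by C8 epimerization (2) and removal of C12 (α-hydroxylation to 3, reduction to triol 4, glycol cleavage). Three stereocenters are bought and the fourth is set by equilibration, so no skeletal bond of the decalin has to be made.

Aldehyde 17. 17 is traced through the vinylogous formamide 15 to 1,1,2-trimethoxyethane 13 (one carbon from DMF). The chloroalkene geometry required is the one with chlorine trans to the formyl group, expected to be the stable isomer.

**Roads not taken**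

Alternative 1: Ring A is cut at C1–C10. In the forward sense the phenoxide of bromide A1 attacks the tethered primary bromide through its methylated ortho carbon and gives the cyclohexa-2,4-dienone A2, creating the quaternary C10 in the ring-forming step.
- Merits: a short, fully synthetic entry to the bicycle from an arene; either enantiomer and ring-A analogues are within reach. In this flexibility it is better than the chosen plan, which is tied to one natural lactone.
- Weak points: A2 has only C10 as a stereocenter, so the dearomatization must be made enantioselective by an external chiral agent. C5, C8 and C9 must then be set one by one from a dienone, including a one-carbon homologation of the hindered C9 ketone and a tertiary alcohol at C8.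
- Comparison: ring C, the real difficulty, is not addressed at all. The chosen plan reaches aldehyde 6 in five steps with all four centers secured, which Alternative 1 cannot match in step count.

Alternative 2: Rings A and B are cut at C4–C5 and C9–C10. MeAlCl2 opens the (S)-epoxide of the acyclic β-keto ester A3, and the alkene and the enol carbon add in turn to give the hydroxy keto ester A4.
- Merits: C5, C9 and C10 come from a single catalyst-derived epoxide stereocenter in one step. The C8 ketone should accept a methyl nucleophile anti to the axial C10 methyl, which would give the 8β-alcohol directly. In that respect it is as good as or better than the acid epimerization used here.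
- Weak points: the 3β-hydroxyl of A4 is not in the target and must be removed. The β-keto ester enolizes under organometallic addition. The ester must be brought to the aldehyde level. Cation–olefin bicyclizations terminated by β-keto esters are rarely efficient.
- Comparison: roughly twice as many steps would be needed to reach the oxidation pattern of 6, and again nothing is contributed to ring C. The chosen plan sets cheap chiral-pool material and a four-step degradation against the generality of Alternative 2.

Alternative 3: Ring B is cut at C8–C9. The enamine of the aldehyde in keto aldehyde A5 adds to the methyl ketone under equilibrating conditions, and the aldol A6 with equatorial methyl and axial hydroxyl at C8 should predominate.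
- Merits: A6 is the same compound as 5, so this road is a rival only to steps 1–4, not to the key step. It sets C8 and C9 by thermodynamics in one operation and is independent of natural material.
- Weak points: A5, with its vicinal C5/C10 centers and a quaternary carbon, needs an enantioselective synthesis of several steps. The aldol product is prone to dehydration to the conjugated enal and to retro-aldol under the amine conditions that form it.
- Comparison: the chosen plan reaches 5 from 1 in four steps with no stereochemical decision except the C8 equilibration. The aldol route would win only if 1 were unavailable or if isotopic or skeletal variants of ring B were wanted.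

Key step: step 11

Remark on the chemistry: drimane numbering is used for the decalin (C11 on C9) and primed numbers for ring C. 23 is drawn as its 2′-hydroxy-4′-oxo tautomer, which will equilibrate with the 4′-hydroxy-2′-oxo form in solution.

**Route**

Step 1
Reactants: 1 (+)-sclareolide
Product: 2 8-epi-sclareolide
Conditions: conc. H2SO4, HCO2H, 55 °C
Reagents that add atoms: none
Why: Acid-mediated alkyl–oxygen ionization at C8 and re-closure equilibrate the lactone; the cis-fused isomer with equatorial C8 methyl and axial oxygen is the thermodynamic product, which sets the 8β-oxygen of the target.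

Step 2
Reactants: 2 8-epi-sclareolide
Product: 3 11-hydroxy-8-epi-sclareolide (C11 epimers)
Conditions: KN(SiMe3)2, THF, −78 °C; then 2-(phenylsulfonyl)-3-phenyloxaziridine, −78 °C
Reagents that add atoms: 2-(phenylsulfonyl)-3-phenyloxaziridine, O=S(=O)(c1ccccc1)N1OC1c1ccccc1
Why: Enolate α-hydroxylation with an N-sulfonyloxaziridine; the new C11 center is not controlled and need not be, because C11 becomes a carbonyl carbon in step 4.

Step 3
Reactants: 3 11-hydroxy-8-epi-sclareolide
Product: 4 8-epi-13,14,15,16-tetranorlabdane-8,11,12-triol (C11 epimers)
Conditions: LiAlH4, THF, 0 → 40 °C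
Reagents that add atoms: none
Why: Hydride reduction of the lactone to the primary alcohol frees the tertiary C8 hydroxyl and leaves a 1,2-diol at C11/C12.

Step 4
Reactants: 4 8-epi-13,14,15,16-tetranorlabdane-8,11,12-triol
Product: 5 8β-hydroxydriman-11-al
Conditions: NaIO4, THF–H2O, 0 → 23 °C
Reagents that add atoms: none
Why: Malaprade glycol cleavage excises C12 as formaldehyde; the C8 hydroxyl is 1,3 to C11 and is not cleaved, and the near-neutral medium avoids retro-aldol and dehydration of the β-hydroxy aldehyde.

Step 5
Reactants: 5 8β-hydroxydriman-11-al
Product: 6 8β-(triethylsilyloxy)driman-11-al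
Conditions: Et3SiOTf, 2,6-lutidine, CH2Cl2, −78 → 0 °C
Reagents that add atoms: triethylsilyl trifluoromethanesulfonate, CC[Si](CC)(CC)OS(=O)(=O)C(F)(F)F
Why: Silyl triflate silylation of a hindered tertiary alcohol; the ether blocks retro-aldol, removes the chelating hydroxyl before step 6 and later keeps the 8β-oxygen out of the cationic chemistry.

Step 6
Reactants: 6 8β-(triethylsilyloxy)driman-11-al; 7 ethoxyacetylene
Product: 9 (11S)-11-(ethoxyethynyl)-8β-(triethylsilyloxy)driman-11-ol, via lithium ethoxyacetylide 8 (not isolated)
Conditions: 7, n-BuLi, THF, −78 °C; then 6, −78 °C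
Reagents that add atoms: none
Why: 1,2-Addition of a small, highly nucleophilic acetylide to a hindered aldehyde. Under non-chelating conditions the polar Felkin–Anh model applies: the carbonyl oxygen turns away from the C8–O dipole toward the C10 flank and the acetylide enters from the open α face beside H9 (the β face is closed by the axial C8 and C10 substituents), which should give the (11S) alcohol.

Step 7
Reactants: 9 (11S)-11-(ethoxyethynyl)-8β-(triethylsilyloxy)driman-11-ol
Product: 12 (aS)-11-(2-ethoxyethenylidene)-8β-(triethylsilyloxy)drimane, via N-sulfonylhydrazine 10 (not isolated), via propargylic diazene 11 (not isolated)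
Conditions: 2-nitrobenzenesulfonylhydrazide, PPh3, diethyl azodicarboxylate, N-methylmorpholine, −30 → 23 °C
Reagents that add atoms: none
Why: Myers allene synthesis: Mitsunobu displacement with inversion gives 10, loss of sulfinic acid gives diazene 11, and its retro-ene loss of N2 delivers hydrogen to C2′ on the face the nitrogen leaves. The net anti transposition converts the (11S) center stereospecifically into the (aS) axis. The basic solvent takes up the sulfinic acid, which would otherwise attack the ynol and allenyl ethers.

Step 8
Reactants: 13 1,1,2-trimethoxyethane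
Product: 15 3-(dimethylamino)-2-methoxyacrolein, via vinamidinium chloride 14 (not isolated)
Conditions: POCl3, DMF, 0 → 70 °C; then aq. K2CO3
Reagents that add atoms: N,N-dimethylformamide, CN(C)C=O; water, O
Why: Vilsmeier–Haack–Arnold formylation of the enol ether released from the acetal gives the 2-methoxy trimethinium salt, and mild basic hydrolysis stops at the vinylogous formamide.

Step 9
Reactants: 15 3-(dimethylamino)-2-methoxyacrolein
Product: 17 (Z)-3-chloro-2-methoxyacrolein, via chloropropeniminium chloride 16 (not isolated)
Conditions: (COCl)2, CH2Cl2, 0 °C; then H2O, 0 °C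
Reagents that add atoms: oxalyl chloride, ClC(=O)C(=O)Cl; water, O
Why: O-Acylation of the vinylogous amide and chloride addition–elimination give the β-chlorovinyl iminium salt, whose hydrolysis at the iminium carbon frees the β-chloroacrolein. The extended isomer with chlorine trans to the formyl group (Z by the sequence rule) is expected to be the stable one. The aldehyde is used at once.

Step 10
Reactants: 12 (aS)-11-(2-ethoxyethenylidene)-8β-(triethylsilyloxy)drimane; 17 (Z)-3-chloro-2-methoxyacrolein
Product: 19 (1Z)-1-chloro-4-ethoxy-2-methoxy-6-[8β-(triethylsilyloxy)-11-nordriman-9-yl]hexa-1,4,5-trien-3-ol with (aS) axis (C3′ epimers), via 1-lithioallene 18 (not isolated)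
Conditions: n-BuLi, THF, −78 °C; then 17, −78 °C
Reagents that add atoms: none
Why: α-Lithiation of a 1-alkoxyallene (the C2′–H next to oxygen is the kinetic site, C11–H is shielded by the decalin) and 1,2-addition to the aldehyde. The sp2 C–Li bond replaces C–H with retention, so the axis is kept at −78 °C. C3′ is formed without control and both epimers serve in step 11.

Step 11
Reactants: 19 (1Z)-1-chloro-4-ethoxy-2-methoxy-6-[8β-(triethylsilyloxy)-11-nordriman-9-yl]hexa-1,4,5-trien-3-ol
Product: 21 (4E,5R)-5-chloro-3-ethoxy-4-[8β-(triethylsilyloxy)driman-11-ylidene]cyclopent-2-en-1-one, via trifluoroacetate 20 (not isolated)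
Conditions: n-BuLi (1 equiv), Et2O, −78 °C; (CF3CO)2O, −78 → −20 °C; then aq. NaH2PO4/Na2HPO4 (pH 7), 0 °C
Reagents that add atoms: water, O
Why: Proposed new method: trifluoroacetylation of the lithium alkoxide of 19 and ionization of 20 give the pentadienyl cation C1′=C2′(OEt)–C3′–C4′(OMe)=C5′HCl, whose thermal conrotatory 4π electrocyclization joins C1′ to C5′ and closes ring C as a five-membered carbocycle. The closest known reaction type is the cationic cyclopentannulation of 1-lithio-1-alkoxyallene adducts of enones and enals (ionization of the carbinol with (CF3CO)2O, ring closure with axial-to-central chirality transfer), extended here to a 2-alkoxy-3-chloroallyl terminus. The alkoxy groups on C2′ and C4′ do little for the open cation but make the cyclized ion a 1,3-dialkoxyallyl cation, so closure should be fast and irreversible. The selectivity needed is torquoselectivity: C9 on the allene terminus lies out of the pentadienyl plane and turns away from C5′, which fixes the sense of conrotation and puts C9 cis to C2′ on the C11=C1′ bond. Because chlorine occupies the outside position of the (Z)-chloroalkene, the (aS) axis then delivers C5′ as R. C3′ becomes sp2, so both carbinol epimers converge. No amine base is used, because the cyclized cation has an acidic C5′–H whose removal would erase the new stereocenter; lithium trifluoroacetate is too weak a base for that. On the neutral aqueous quench water adds to the less hindered, chlorine-activated C4′ terminus and the hemiketal loses methanol, leaving the C4′ ketone and the C2′ ethyl enol ether.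

Step 12
Reactants: 21 (4E,5R)-5-chloro-3-ethoxy-4-[8β-(triethylsilyloxy)driman-11-ylidene]cyclopent-2-en-1-one
Product: 22 (4E,5R)-5-chloro-3-hydroxy-4-[8β-(triethylsilyloxy)driman-11-ylidene]cyclopent-2-en-1-one
Conditions: 0.5 M HCl, THF–H2O, 0 °C
Reagents that add atoms: water, O
Why: Acid hydrolysis of a vinylogous ester by addition of water at C2′ and loss of ethanol. The silyl ether is kept so that the 8β-oxygen cannot displace ethanol intramolecularly. Dilute acid at 0 °C should not enolize C5′; any material that loses the silyl group early converges on 23 in step 13.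

Step 13
Reactants: 22 (4E,5R)-5-chloro-3-hydroxy-4-[8β-(triethylsilyloxy)driman-11-ylidene]cyclopent-2-en-1-one
Product: 23 (4E,5R)-5-chloro-3-hydroxy-4-(8β-hydroxydriman-11-ylidene)cyclopent-2-en-1-one
Conditions: HF·pyridine, pyridine, THF, 0 → 23 °C
Reagents that add atoms: none
Why: Fluoride cleavage of the tertiary silyl ether under pyridine-buffered conditions, which are neither basic enough to epimerize C5′ nor acidic enough to dehydrate the tertiary alcohol onto the vinylogous acid.

**Compound list**

1 | (+)-sclareolide | CC1(C)CCC[C@]2(C)[C@H]3CC(=O)O[C@]3(C)CC[C@@H]12 | starting material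
2 | 8-epi-sclareolide | CC1(C)CCC[C@]2(C)[C@H]3CC(=O)O[C@@]3(C)CC[C@@H]12 | intermediate
3 | 11-hydroxy-8-epi-sclareolide (C11 epimers) | CC1(C)CCC[C@]2(C)[C@H]3C(O)C(=O)O[C@@]3(C)CC[C@@H]12 | intermediate
4 | 8-epi-13,14,15,16-tetranorlabdane-8,11,12-triol (C11 epimers) | CC1(C)CCC[C@]2(C)[C@@H](C(O)CO)[C@@](C)(O)CC[C@@H]12 | intermediate
5 | 8β-hydroxydriman-11-al | CC1(C)CCC[C@]2(C)[C@@H](C=O)[C@@](C)(O)CC[C@@H]12 | intermediate
6 | 8β-(triethylsilyloxy)driman-11-al | CC1(C)CCC[C@]2(C)[C@@H](C=O)[C@@](C)(O[Si](CC)(CC)CC)CC[C@@H]12 | intermediate
7 | ethoxyacetylene | CCOC#C | starting material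
8 | lithium ethoxyacetylide | CCOC#C[Li] | intermediate
9 | (11S)-11-(ethoxyethynyl)-8β-(triethylsilyloxy)driman-11-ol | CC1(C)CCC[C@]2(C)[C@@H]([C@H](O)C#COCC)[C@@](C)(O[Si](CC)(CC)CC)CC[C@@H]12 | intermediate
10 | N-[(11R)-11-(ethoxyethynyl)-8β-(triethylsilyloxy)driman-11-yl]-2-nitrobenzenesulfonohydrazide | CC1(C)CCC[C@]2(C)[C@@H]([C@@H](N(N)S(=O)(=O)c3ccccc3[N+](=O)[O-])C#COCC)[C@@](C)(O[Si](CC)(CC)CC)CC[C@@H]12 | intermediate
11 | (11R)-11-diazenyl-11-(ethoxyethynyl)-8β-(triethylsilyloxy)drimane | CC1(C)CCC[C@]2(C)[C@@H]([C@@H](N=N)C#COCC)[C@@](C)(O[Si](CC)(CC)CC)CC[C@@H]12 | intermediate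
12 | (aS)-11-(2-ethoxyethenylidene)-8β-(triethylsilyloxy)drimane | CC1(C)CCC[C@]2(C)[C@@H](C([H])=[C@]=C(OCC)[H])[C@@](C)(O[Si](CC)(CC)CC)CC[C@@H]12 | intermediate
13 | 1,1,2-trimethoxyethane | COCC(OC)OC | starting material
14 | N-[3-(dimethylamino)-2-methoxyprop-2-en-1-ylidene]-N-methylmethanaminium chloride | CN(C)C=C(OC)C=[N+](C)C.[Cl-] | intermediate
15 | 3-(dimethylamino)-2-methoxyacrolein (configurationally mobile enaminal) | CN(C)C=C(OC)C=O | intermediate
16 | N-(3-chloro-2-methoxyprop-2-en-1-ylidene)-N-methylmethanaminium chloride | C[N+](C)=CC(OC)=CCl.[Cl-] | intermediate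
17 | (Z)-3-chloro-2-methoxyacrolein | O=C/C(OC)=C/Cl | intermediate
18 | (aS)-11-(2-ethoxy-2-lithioethenylidene)-8β-(triethylsilyloxy)drimane | CC1(C)CCC[C@]2(C)[C@@H](C([H])=[C@]=C(OCC)[Li])[C@@](C)(O[Si](CC)(CC)CC)CC[C@@H]12 | intermediate
19 | (1Z)-1-chloro-4-ethoxy-2-methoxy-6-[8β-(triethylsilyloxy)-11-nordriman-9-yl]hexa-1,4,5-trien-3-ol, (aS) axis, C3′ epimers | CC1(C)CCC[C@]2(C)[C@@H](C([H])=[C@]=C(OCC)C(O)/C(OC)=C/Cl)[C@@](C)(O[Si](CC)(CC)CC)CC[C@@H]12 | intermediate
20 | trifluoroacetate of 19 | CC1(C)CCC[C@]2(C)[C@@H](C([H])=[C@]=C(OCC)C(OC(=O)C(F)(F)F)/C(OC)=C/Cl)[C@@](C)(O[Si](CC)(CC)CC)CC[C@@H]12 | intermediate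
21 | (4E,5R)-5-chloro-3-ethoxy-4-[8β-(triethylsilyloxy)driman-11-ylidene]cyclopent-2-en-1-one | CC1(C)CCC[C@]2(C)[C@@H](/C=C3\C(OCC)=CC(=O)[C@@H]3Cl)[C@@](C)(O[Si](CC)(CC)CC)CC[C@@H]12 | intermediate
22 | (4E,5R)-5-chloro-3-hydroxy-4-[8β-(triethylsilyloxy)driman-11-ylidene]cyclopent-2-en-1-one | CC1(C)CCC[C@]2(C)[C@@H](/C=C3\C(O)=CC(=O)[C@@H]3Cl)[C@@](C)(O[Si](CC)(CC)CC)CC[C@@H]12 | intermediate
23 | (4E,5R)-5-chloro-3-hydroxy-4-(8β-hydroxydriman-11-ylidene)cyclopent-2-en-1-one (CNP0279879.2) | CC1(C)CCC[C@]2(C)[C@@H](/C=C3\C(O)=CC(=O)[C@@H]3Cl)[C@@](C)(O)CC[C@@H]12 | target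

**Step count and uncertain steps**

Total step count: 13. Longest linear sequence: 11 (steps 1–7 and 10–13); steps 8 and 9 make the aldehyde fragment.

Step 11 (key step).
- Most likely failure: loss of the C5′ configuration by proton loss from the cyclized dialkoxyallyl cation, or protonation of the allenyl ether before closure if any free acid arises. A secondary risk is capture of water at C2′ instead of C4′, which would shift the enol ether to the other oxygen; that would not matter after step 12.
- Why: the open cation is not stabilized by its alkoxy groups, so ionization may need temperatures at which these side processes compete.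
- Fallback (known chemistry): from 6, a Horner–Wadsworth–Emmons olefination would be run with diethyl (2-ethoxy-4-oxocyclopent-2-en-1-yl)phosphonate F2. F2 would be made from 3-ethoxycyclopent-2-en-1-one by radical bromination with N-bromosuccinimide to 4-bromo-3-ethoxycyclopent-2-en-1-one F1 and an Arbuzov reaction with P(OEt)3. The olefination would give the chlorine-free alkylidene enone (4Z)-3-ethoxy-4-[8β-(triethylsilyloxy)driman-11-ylidene]cyclopent-2-en-1-one F3. Kinetic deprotonation at C5′ with LiN(SiMe3)2 and chlorination with N-chlorosuccinimide would return to the route at 21. The cost is that alkene geometry and C5′ would then rest on separation and equilibration rather than on the allene axis.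

Step 7.
- Most likely failure: slow Mitsunobu displacement at C11, which is flanked by two quaternary carbons, with competing attack of the activated ynol ether.
- Why: backside entry is possible only in the rotamer that places the leaving group between the axial C8 and C10 substituents.
- Fallback: from 6, Colvin homologation (Me3SiCHN2, LiN(i-Pr)2) would give the terminal alkyne 9-ethynyl-8β-(triethylsilyloxy)-11-nordrimane F4. Alkylation of its lithium acetylide with chloromethyl ethyl ether would give the propargyl ether 9-(3-ethoxyprop-1-yn-1-yl)-8β-(triethylsilyloxy)-11-nordrimane F5. Prototropic isomerization with KOt-Bu would give the allenyl ether as both axial diastereomers, 12 and its (aR) isomer F6. These are separated and F6 is re-equilibrated with base; the route is rejoined at 12. Stereospecificity is given up for chemistry that needs no substitution at C11.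

Step 6.
- Most likely failure: poor facial selectivity, or preference for the (11R) alcohol if lithium bridges the aldehyde and the silyl ether oxygen.
- Why: the two flanks of C11 are sterically similar and the prediction rests on the dipole argument alone.
- Fallback: from 6, the addition would be run without regard to selectivity, giving 9 together with its (11R) epimer F7. The mixture would be oxidized with Dess–Martin periodinane to the ynone 3-ethoxy-1-[8β-(triethylsilyloxy)-11-nordriman-9-yl]prop-2-yn-1-one F8. Corey–Bakshi–Shibata reduction with (S)-1-methyl-3,3-diphenyltetrahydro-1H,3H-pyrrolo[1,2-c][1,3,2]oxazaborole and catecholborane (decalin as the large group) would then give 9 under reagent control.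

Step 10.
- Most likely failure: addition–elimination at the chlorine-bearing carbon of 17 in place of carbonyl addition, or erosion of the axis if the addition is slow.
- Why: 17 is a vinylogous acid chloride and a labile aldehyde.
- Fallback: from 17, oxidation with NaClO2 would give (Z)-3-chloro-2-methoxyacrylic acid F9, and amide coupling would give the Weinreb amide (Z)-3-chloro-N,2-dimethoxy-N-methylacrylamide F10. Acylation of 18 (from 12) would give the allenyl ketone F11, and 1,2-reduction with i-Bu2AlH at −78 °C would rejoin the route at 19.

**Further compounds**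

F1 | step 11 | 4-bromo-3-ethoxycyclopent-2-en-1-one | CCOC1=CC(=O)CC1Br
F2 | step 11 | diethyl (2-ethoxy-4-oxocyclopent-2-en-1-yl)phosphonate | CCOC1=CC(=O)CC1P(=O)(OCC)OCC
F3 | step 11 | (4Z)-3-ethoxy-4-[8β-(triethylsilyloxy)driman-11-ylidene]cyclopent-2-en-1-one | CC1(C)CCC[C@]2(C)[C@@H](/C=C3\C(OCC)=CC(=O)C3)[C@@](C)(O[Si](CC)(CC)CC)CC[C@@H]12
F4 | step 7 | 9-ethynyl-8β-(triethylsilyloxy)-11-nordrimane | CC1(C)CCC[C@]2(C)[C@@H](C#C)[C@@](C)(O[Si](CC)(CC)CC)CC[C@@H]12
F5 | step 7 | 9-(3-ethoxyprop-1-yn-1-yl)-8β-(triethylsilyloxy)-11-nordrimane | CC1(C)CCC[C@]2(C)[C@@H](C#CCOCC)[C@@](C)(O[Si](CC)(CC)CC)CC[C@@H]12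
F6 | step 7 | (aR)-11-(2-ethoxyethenylidene)-8β-(triethylsilyloxy)drimane | CC1(C)CCC[C@]2(C)[C@@H](C([H])=[C@@]=C(OCC)[H])[C@@](C)(O[Si](CC)(CC)CC)CC[C@@H]12
F7 | step 6 | (11R)-11-(ethoxyethynyl)-8β-(triethylsilyloxy)driman-11-ol | CC1(C)CCC[C@]2(C)[C@@H]([C@@H](O)C#COCC)[C@@](C)(O[Si](CC)(CC)CC)CC[C@@H]12
F8 | step 6 | 3-ethoxy-1-[8β-(triethylsilyloxy)-11-nordriman-9-yl]prop-2-yn-1-one | CC1(C)CCC[C@]2(C)[C@@H](C(=O)C#COCC)[C@@](C)(O[Si](CC)(CC)CC)CC[C@@H]12
F9 | step 10 | (Z)-3-chloro-2-methoxyacrylic acid | OC(=O)/C(OC)=C/Cl
F10 | step 10 | (Z)-3-chloro-N,2-dimethoxy-N-methylacrylamide | CON(C)C(=O)/C(OC)=C/Cl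
F11 | step 10 | (1Z)-1-chloro-4-ethoxy-2-methoxy-6-[8β-(triethylsilyloxy)-11-nordriman-9-yl]hexa-1,4,5-trien-3-one, (aS) axis | CC1(C)CCC[C@]2(C)[C@@H](C([H])=[C@]=C(OCC)C(=O)/C(OC)=C/Cl)[C@@](C)(O[Si](CC)(CC)CC)CC[C@@H]12
A1 | alternative 1 | 3-(5-bromo-2-methylpentan-2-yl)-2,6-dimethylphenol | Cc1ccc(C(C)(C)CCCBr)c(C)c1O
A2 | alternative 1 | (8aS)-2,5,5,8a-tetramethyl-6,7,8,8a-tetrahydronaphthalen-1(5H)-one | CC1(C)CCC[C@]2(C)C(=O)C(C)=CC=C12
A3 | alternative 2 | methyl (6E,10S)-10,11-epoxy-7,11-dimethyl-3-oxododec-6-enoate | CC1(C)O[C@H]1CC/C(C)=C/CCC(=O)CC(=O)OC
A4 | alternative 2 | methyl 3β-hydroxy-8-oxo-12-nordriman-11-oate | CC1(C)[C@@H](O)CC[C@]2(C)[C@@H](C(=O)OC)C(=O)CC[C@@H]12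
A5 | alternative 3 | 2-[(1R,2S)-1,3,3-trimethyl-2-(3-oxobutyl)cyclohexyl]acetaldehyde | CC1(C)CCC[C@](C)(CC=O)[C@H]1CCC(C)=O
A6 | alternative 3 | 8β-hydroxydriman-11-al (identical with 5) | CC1(C)CCC[C@]2(C)[C@@H](C=O)[C@@](C)(O)CC[C@@H]12
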